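The numbers in the tables stem from a simulated flask for substances that don't exist; the scatter is artificial.

Start from the left-handed product: the single-handed free catalyst makes it from the left-handed substrate of a racemate under a held gas, and the ash run is this very flask, followed so far.

- ash: left-handed substrate 0.50 M; right-handed substrate 0.50 M; gas 170 mM (held); free catalyst 0.069 mol%; added ligand 0.26 mM; the very flask that is asked about, followed so far
- flask: left-handed substrate 0.50 M; gas 170 mM (held); free catalyst 0.069 mol%; added ligand 0.26 mM; right-handed substrate 0.50 M; time 10 min

ash run (percent of the left-handed substrate and right-handed substrate together charged)

| time / min | left-handed product / % | right-handed substrate / % |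
|---|---|---|
| 1.00 | 0.8 | 49.5 |
| 2.00 | 2.2 | 50.3 |
| 3.00 | 3.4 | 49.6 |
| 4.00 | 4.3 | 50.1 |
| 5.00 | 4.1 | 49.4 |

(scatter of a reading: 0.5 percentage points)

- free catalyst is single-handed; left-handed substrate and right-handed substrate are mirror images of each other, charged as a racemate, each of them at the stated concentration
- at the start none of reagent is dissolved
- what may be going on: free catalyst + left-handed substrate <-> catalyst intermediate A; free catalyst + right-handed substrate <-> catalyst intermediate B; reagent + catalyst intermediate A -> free catalyst + left-handed product; reagent + catalyst intermediate B -> free catalyst + right-handed product; gas <-> reagent; free catalyst + added ligand <-> idle complex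

1. concentration of left-handed product at 10 min, in M
2. concentration of right-handed substrate at 10 min, in M
3. concentration of left-handed substrate at 10 min, in M

Ask first where the flask ends: the left-handed product can reach the left-handed substrate charged, 0.50 M, so the question is how fast it gets there.

For the first way, fit a line through the origin to the ash run, which gives 9.65 mM/min, and divide by the catalyst charged, 0.345 mM. The result is T, the left-handed product made per minute per catalyst charged, a turnover frequency, of 28.0 /min. Held steady, T gives 0.0965 M at 10 min.

For the second way, let the left-handed substrate decay exponentially towards its end, taking the constant from the two last readings alone: 0.0195 /min, which gives 0.0886 M of left-handed product at 10 min.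

The two part, the curve standing lower. Commit to the line, since it rests on the whole ash run, while the curve leans on two readings, each with a scatter of 0.5 percentage points. So my reckoning is 0.0965 M of left-handed product, 0.403 M of left-handed substrate, and 0.498 M of right-handed substrate, the mean of its readings.

The forecast gives 0.075 M of left-handed product, 0.498 M of right-handed substrate and 0.425 M of left-handed substrate, lower than my line for the left-handed product, with the words “allowing for slowing I expect about 7.5% at 10 min”.

The flask gives 0.0967 M of left-handed product, 0.485 M of right-handed substrate and 0.403 M of left-handed substrate.

    free catalyst + left-handed substrate ⇌ catalyst intermediate A (K = 1.10 /M, k = 573 /M/s)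
    free catalyst + right-handed substrate ⇌ catalyst intermediate B (K = 3.10 /M, k = 120 /M/s)
    reagent + catalyst intermediate A → free catalyst + left-handed product (k = 22.9 /M/s)
    reagent + catalyst intermediate B → free catalyst + right-handed product (k = 1.13 /M/s)
    gas ⇌ reagent, rate k5*(csat - [reagent]) (kL = 0.435 /s)
    free catalyst + added ligand ⇌ idle complex, settled at all times (K = 6200 /M)

Put T back on this flask: 0.0967 M over the catalyst charged and 10 min gives 28.0 /min, beside the 28.0 /min read from the ash run. Then take the neighbouring flask, alike except for 0.028 mol% of free catalyst, which is 0.140 mM charged against the same 0.26 mM of added ligand. T times that charge and 10 min gives 0.0392 M. The neighbouring flask gives 0.0388 M of left-handed product, with idle complex holding 30.8% of its catalyst, against 26.3% in this flask.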